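The plan rests on opening the 14-membered carbocycle at C13–C14, the ring bond that joins two oxygen-bearing stereocentres: C13 with its acetate and C14 with the ring oxygen of the cis-fused γ-lactone, threo to each other. A low-valent titanium pinacol coupling of an open-chain C13,C14-dialdehyde exploits this vicinal dioxygen pattern: in one operation it forms the C13–C14 bond, closes the macrocycle and creates both carbinol centres. The precursor is a linear chain carrying the 12S methyl centre, the 7S allylic silyl ether beside the C8 exo-methylene, the E C3–C4 alkene (the later epoxide) and, on C1, a tert-butyl acetate arm that becomes the lactone.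

Key step: step 16

Remark (numbering and assumption): cembrane numbering is used (C1 lactone-fused CH, C2 CH2, C3–C4 epoxide with methyl on C4, C5–C6 CH2, C7 CH–OAc, C8 carbon bearing the exo-methylene C19, C9–C11 CH2, C12 CH–CH3, C13 CH–OAc, C14 lactone CH–O, C15/C16/C17 lactone α-carbon, carbonyl and methylene); the target is read as (1S,3R,4R,7S,12S,13R,14R) with a cis-fused lactone and a trans epoxide.

Step 1
Reactants: 1 geranyl acetate
Product: 2 (E)-6,7-epoxy-3,7-dimethyloct-2-en-1-yl acetate (racemic at the epoxide CH)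
Conditions: mCPBA (1.05 equiv), NaHCO3, CH2Cl2, 0 °C
Reagents that add atoms: mCPBA, O=C(OO)c1cccc(Cl)c1
Why: Prilezhaev epoxidation should pick the electron-rich 6,7-alkene because the 2,3-alkene is deactivated by the allylic acetate, and the new centre may stay racemic because this carbon is excised in step 6.

Step 2
Reactants: 2 (E)-6,7-epoxy-3,7-dimethyloct-2-en-1-yl acetate
Product: 3 (E)-6,7-epoxy-3,7-dimethyloct-2-en-1-ol
Conditions: K2CO3 (0.2 equiv), MeOH, 0 °C to rt
Reagents that add atoms: none
Why: Carbonate-catalysed transesterification with methanol (Zemplén-type deacetylation) should free the allylic alcohol while the trisubstituted epoxide is inert to cold methoxide.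

Step 3
Reactants: 3 (E)-6,7-epoxy-3,7-dimethyloct-2-en-1-ol
Product: 5 (E)-1-bromo-6,7-epoxy-3,7-dimethyloct-2-ene, via mesylate 4 (not isolated)
Conditions: MsCl, Et3N, THF, −40 °C; then LiBr, THF, 0 °C
Reagents that add atoms: lithium bromide, [Li+].[Br-]
Why: Mesylation followed by SN2 displacement with bromide (Finkelstein-type) at the primary allylic carbon should give the bromide with the E geometry kept and, in the absence of protic acid, with the epoxide intact.

Step 4
Reactants: 6 mono-tert-butyl succinate (4-tert-butoxy-4-oxobutanoic acid); 7 (S)-4-benzyl-1,3-oxazolidin-2-one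
Product: 9 tert-butyl 4-[(4S)-4-benzyl-2-oxo-1,3-oxazolidin-3-yl]-4-oxobutanoate, via mixed pivalic anhydride 8 (not isolated)
Conditions: t-BuCOCl, Et3N, THF, −20 °C; then 7, LiCl, −20 °C to rt
Reagents that add atoms: none
Why: N-Acylation of the oxazolidinone by the mixed pivalic anhydride under LiCl/Et3N activation should occur at the unhindered succinyl carbonyl and leave the tert-butyl ester untouched.

Step 5
Reactants: 9 tert-butyl 4-[(4S)-4-benzyl-2-oxo-1,3-oxazolidin-3-yl]-4-oxobutanoate; 5 (E)-1-bromo-6,7-epoxy-3,7-dimethyloct-2-ene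
Product: 11 tert-butyl (3S,5E)-3-{[(4S)-4-benzyl-2-oxo-1,3-oxazolidin-3-yl]carbonyl}-9,10-epoxy-6,10-dimethylundec-5-enoate (both epoxide epimers), via sodium Z-enolate 10 (not isolated)
Conditions: NaN(SiMe3)2 (1.05 equiv), THF, −78 °C; then 5 (1.3 equiv), −78 to −40 °C
Reagents that add atoms: none
Why: Evans asymmetric alkylation, in which the imide α-CH2 is more acidic than the ester α-CH2, the chelated sodium Z-enolate is shielded on one face by the benzyl group, and SN2 attack on the primary allylic bromide from the open face should set C1 as S while the epoxide is not touched at −78 °C.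

Step 6
Reactants: 11 tert-butyl (3S,5E)-3-{[(4S)-4-benzyl-2-oxo-1,3-oxazolidin-3-yl]carbonyl}-9,10-epoxy-6,10-dimethylundec-5-enoate
Product: 13 tert-butyl (3S,5E)-3-{[(4S)-4-benzyl-2-oxo-1,3-oxazolidin-3-yl]carbonyl}-6-methyl-9-oxonon-5-enoate (C7 aldehyde), via 9,10-diol 12 (not isolated)
Conditions: H5IO6 (1.2 equiv), THF/H2O, 0 °C
Reagents that add atoms: none
Why: Periodic acid should hydrolyse the epoxide to the glycol and cleave it at once (Malaprade glycol cleavage) to the C7 aldehyde and acetone, conditions under which the trisubstituted alkene, the imide and the tert-butyl ester are stable and C1, which is not α to the new aldehyde, cannot epimerise.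

Step 7
Reactants: 14 hept-6-ynoic acid
Product: 15 6-iodohept-6-enoic acid
Conditions: NaI, Me3SiCl, H2O (0.5 equiv), MeCN, rt
Reagents that add atoms: sodium iodide, [Na+].[I-]
Why: Hydrogen iodide generated in situ should add to the terminal alkyne in the Markovnikov sense (alkyne hydroiodination) to give the 2-iodo-1-alkene, and doing this first keeps the acid away from every sensitive group of the later route.

Step 8
Reactants: 15 6-iodohept-6-enoic acid; 7 (S)-4-benzyl-1,3-oxazolidin-2-one
Product: 17 (4S)-4-benzyl-3-(6-iodohept-6-enoyl)-1,3-oxazolidin-2-one, via mixed pivalic anhydride 16 (not isolated)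
Conditions: t-BuCOCl, Et3N, THF, −20 °C; then 7, LiCl, −20 °C to rt
Reagents that add atoms: none
Why: Mixed-anhydride N-acylation of the oxazolidinone, as in step 4, should give the imide without touching the alkenyl iodide.

Step 9
Reactants: 17 (4S)-4-benzyl-3-(6-iodohept-6-enoyl)-1,3-oxazolidin-2-one
Product: 19 (4S)-4-benzyl-3-[(2S)-6-iodo-2-methylhept-6-enoyl]-1,3-oxazolidin-2-one, via sodium Z-enolate 18 (not isolated)
Conditions: NaN(SiMe3)2 (1.1 equiv), THF, −78 °C; then MeI (5 equiv), −78 °C
Reagents that add atoms: iodomethane, CI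
Why: Evans asymmetric methylation, in which the chelated sodium Z-enolate is methylated on the face away from the benzyl group, should set C12 as S, and the minor diastereomer is removable by chromatography at this stage.

Step 10
Reactants: 13 tert-butyl (3S,5E)-3-{[(4S)-4-benzyl-2-oxo-1,3-oxazolidin-3-yl]carbonyl}-6-methyl-9-oxonon-5-enoate; 19 (4S)-4-benzyl-3-[(2S)-6-iodo-2-methylhept-6-enoyl]-1,3-oxazolidin-2-one
Product: 21 tert-butyl (3S,5E,14S)-15-[(4S)-4-benzyl-2-oxo-1,3-oxazolidin-3-yl]-3-{[(4S)-4-benzyl-2-oxo-1,3-oxazolidin-3-yl]carbonyl}-9-hydroxy-6,14-dimethyl-10-methylidene-15-oxopentadec-5-enoate (both C7 epimers; chain C9 is C7), via alkenylchromium dichloride 20 (not isolated)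
Conditions: CrCl2 (4 equiv), NiCl2 (1 mol %), DMSO, rt; 19 (1.5 equiv)
Reagents that add atoms: none
Why: Nozaki–Hiyama–Kishi coupling, in which zerovalent nickel inserts into the C–I bond and transmetalation gives an alkenyl derivative of trivalent chromium that adds only to the aldehyde in the presence of the imides and the ester, should form the C7–C8 bond, C7 being left uncontrolled because the next step removes the centre.

Step 11
Reactants: 21 C7-epimeric allylic alcohols
Product: 22 tert-butyl (3S,5E,14S)-15-[(4S)-4-benzyl-2-oxo-1,3-oxazolidin-3-yl]-3-{[(4S)-4-benzyl-2-oxo-1,3-oxazolidin-3-yl]carbonyl}-6,14-dimethyl-10-methylidene-9,15-dioxopentadec-5-enoate (C7 ketone)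
Conditions: Dess–Martin periodinane (1.5 equiv), NaHCO3, CH2Cl2, 0 °C to rt
Reagents that add atoms: none
Why: Dess–Martin oxidation should converge both C7 epimers on the α-methylene ketone under buffered, non-enolising conditions that leave C1 and C12 alone.

Step 12
Reactants: 22 C7 ketone
Product: 23 tert-butyl (3S,5E,9S,14S)-15-[(4S)-4-benzyl-2-oxo-1,3-oxazolidin-3-yl]-3-{[(4S)-4-benzyl-2-oxo-1,3-oxazolidin-3-yl]carbonyl}-9-hydroxy-6,14-dimethyl-10-methylidene-15-oxopentadec-5-enoate (7S alcohol)
Conditions: (R)-2-methyl-CBS-oxazaborolidine [(3aR)-1-methyl-3,3-diphenyltetrahydro-1H,3H-pyrrolo[1,2-c][1,3,2]oxazaborole] (0.5 equiv), catecholborane (2 equiv), toluene, −78 °C; then MeOH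
Reagents that add atoms: none
Why: Corey–Bakshi–Shibata reduction, in which the ketone binds to the catalyst boron with the branched alkenyl group as the large substituent and the CH2 chain as the small one, should deliver hydride from the (R)-catalyst to give the 7S allylic alcohol, and catecholborane at −78 °C neither hydroborates the alkenes nor reduces the imides.

Step 13
Reactants: 23 7S alcohol
Product: 24 tert-butyl (3S,5E,9S,14S)-15-[(4S)-4-benzyl-2-oxo-1,3-oxazolidin-3-yl]-3-{[(4S)-4-benzyl-2-oxo-1,3-oxazolidin-3-yl]carbonyl}-9-(tert-butyldiphenylsilyloxy)-6,14-dimethyl-10-methylidene-15-oxopentadec-5-enoate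
Conditions: t-BuPh2SiCl, imidazole, 4-(dimethylamino)pyridine (cat.), DMF, rt to 40 °C
Reagents that add atoms: tert-butyl(chloro)diphenylsilane, CC(C)(C)[Si](Cl)(c1ccccc1)c1ccccc1
Why: Imidazole-promoted silylation of the secondary allylic alcohol should proceed without touching the imides, and the tert-butyldiphenylsilyl group is chosen because it outlasts the acid of step 17.

Step 14
Reactants: 24 bis-imide silyl ether
Product: 25 tert-butyl (3S,5E,9S,14S)-9-(tert-butyldiphenylsilyloxy)-15-hydroxy-3-(hydroxymethyl)-6,14-dimethyl-10-methylidenepentadec-5-enoate (C13,C14-diol)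
Conditions: LiBH4 (3 equiv), MeOH (3 equiv), THF, 0 °C
Reagents that add atoms: none
Why: Reductive cleavage of N-acyl oxazolidinones by LiBH4 should release both auxiliaries and give the C13 and C14 primary alcohols in one operation without epimerising C12 or C1, while the tert-butyl ester (unlike a methyl ester) is neither reduced nor lactonised by the neighbouring C14 hydroxyl.

Step 15
Reactants: 25 C13,C14-diol
Product: 26 tert-butyl (3S,5E,9S,14S)-9-(tert-butyldiphenylsilyloxy)-3-formyl-6,14-dimethyl-10-methylidene-15-oxopentadec-5-enoate (seco C13,C14-dialdehyde)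
Conditions: Dess–Martin periodinane (3 equiv), NaHCO3, CH2Cl2, 0 °C to rt; filtered through a short silica pad and used at once
Reagents that add atoms: none
Why: Double Dess–Martin oxidation under bicarbonate buffer should give the dialdehyde without epimerising the two α-stereocentres C12 and C1.

Step 16
Reactants: 26 seco C13,C14-dialdehyde
Product: 27 tert-butyl 2-[(1S,3E,7S,12S,13R,14R)-7-(tert-butyldiphenylsilyloxy)-13,14-dihydroxy-4,12-dimethyl-8-methylidenecyclotetradec-3-en-1-yl]acetate (macrocyclic threo 13,14-diol)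
Conditions: TiCl3(DME)1.5 (12 equiv), Zn–Cu couple (30 equiv), DME, reflux, 3 h; then 25 °C, 26 in DME added by syringe pump over 30 h (final about 2 mM), 6 h more; 20% aq. K2CO3
Reagents that add atoms: none
Why: Electron transfer from low-valent titanium turns each aldehyde into a titanium-bound ketyl, the two ketyls couple at carbon on a titanium-bridged template, and the resulting pinacolate is hydrolysed to the diol on aqueous K2CO3 work-up. The closest known reaction type is the McMurry-type intramolecular pinacol coupling of long-chain dialdehydes to macrocyclic 1,2-diols, run at 25 °C so that deoxygenation to the alkene does not follow. The 14-membered carbocycle closes end to end by ketyl–ketyl recombination between C13 and C14 (formally a 14-exo-trig closure if seen as attack of the C13 ketyl on the C14 carbonyl), helped by slow addition, by the metal template and by the chain bends at the E C3–C4 alkene and the C7 branch. C13 should be set by Felkin–Anh 1,2-induction from the C12 methyl centre, which gives the required 12,13-syn relation (13R), and C14 by the preference of titanium macro-pinacol couplings for the threo diol, in which the two chain ends lie anti on the bridged pinacolate, with only weak help from C1. The step needs chemoselectivity for the two aldehydes, which the substrate secures because the tert-butyl ester, the silyl ether and the unactivated alkenes are not reduced under these conditions (samarium ketyls would be more prone to add to the C8 methylene) and the reducible epoxide is introduced only in step 23. It also needs the (13R,14R) isomer out of four, and this diastereoselectivity is the main uncertainty of the whole route.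

Step 17
Reactants: 27 macrocyclic threo 13,14-diol
Product: 29 (1S,3E,7S,12S,13R,14R)-7-(tert-butyldiphenylsilyloxy)-13-hydroxy γ-lactone (C14–O–C16(=O)–C15H2–C1, cis-fused to the 14-membered ring; 4,12-dimethyl, 8-methylidene, 3E-alkene), via dihydroxy acid 28 (not isolated)
Conditions: CF3CO2H/CH2Cl2 (1:10), 0 °C; then aq. NaHCO3
Reagents that add atoms: none
Why: Acidolysis of the tert-butyl ester (loss of isobutene) followed by spontaneous lactonisation of the γ-hydroxy acid should close the five-membered lactone on the C14 oxygen, favoured kinetically and thermodynamically over the six-membered alternative through C13–OH, with retention at C14 so that the ring fusion is cis.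

Step 18
Reactants: 29 13-hydroxy lactone
Product: 30 13-O-triethylsilyl ether of 29
Conditions: Et3SiOTf, 2,6-lutidine, CH2Cl2, −78 °C
Reagents that add atoms: triethylsilyl trifluoromethanesulfonate, CC[Si](CC)(CC)OS(=O)(=O)C(F)(F)F
Why: Silylation of the hindered C13 hydroxyl with the silyl triflate and 2,6-lutidine should leave the lactone α-CH2 as the only acidic site for the next step and rule out migration of the lactone acyl group to C13 under base.

Step 19
Reactants: 30 bis-silylated lactone
Product: 32 C15-(dimethylaminomethyl) lactone (Mannich base; C15 epimers), via lithium enolate 31 (not isolated)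
Conditions: LiN(i-Pr)2 (1.3 equiv), THF, −78 °C; then dimethyl(methylene)ammonium iodide (3 equiv), −78 °C to rt
Reagents that add atoms: dimethyl(methylene)ammonium iodide, C=[N+](C)C.[I-]
Why: Mannich reaction of the lithium lactone enolate with Eschenmoser's salt should install the C17 carbon at C15, and the configuration created at C15 is irrelevant because it is lost in step 20.

Step 20
Reactants: 32 Mannich base
Product: 34 (1S,3E,7S,12S,13R,14R)-7-(tert-butyldiphenylsilyloxy)-13-(triethylsilyloxy)cembra-3,8(19),15(17)-trien-16,14-olide (α-methylene lactone), via trimethylammonium iodide 33 (not isolated)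
Conditions: MeI (excess), THF/MeOH, rt; then aq. NaHCO3, CH2Cl2, rt
Reagents that add atoms: none
Why: Quaternisation of the amine and base-induced β-elimination of trimethylamine (Hofmann-type, E1cB) should give the exocyclic α-methylene lactone without touching any stereocentre.

Step 21
Reactants: 34 bis-silylated α-methylene lactone
Product: 35 (1S,3E,7S,12S,13R,14R)-7,13-dihydroxycembra-3,8(19),15(17)-trien-16,14-olide
Conditions: HF·pyridine, pyridine, THF, 0 °C to rt
Reagents that add atoms: none
Why: Fluoride-driven desilylation with buffered HF·pyridine should remove both silyl ethers under conditions that the α-methylene lactone and the alkenes tolerate.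

Step 22
Reactants: 35 7,13-diol
Product: 36 (1S,3E,7S,12S,13R,14R)-7,13-diacetoxycembra-3,8(19),15(17)-trien-16,14-olide
Conditions: Ac2O, pyridine, 4-(dimethylamino)pyridine (cat.), CH2Cl2, 0 °C to rt
Reagents that add atoms: acetic anhydride, CC(=O)OC(C)=O
Why: Pyridine/DMAP-catalysed acetylation (nucleophilic acyl transfer) should esterify both secondary alcohols with retention.

Step 23
Reactants: 36 diacetate triene
Product: 37 (1S,3R,4R,7S,12S,13R,14R)-7,13-diacetoxy-3,4-epoxycembra-8(19),15(17)-dien-16,14-olide (CNP0323853.2)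
Conditions: D-fructose-derived Shi ketone (1,2:4,5-di-O-isopropylidene-β-D-erythro-2,3-hexodiulo-2,6-pyranose, 0.5 equiv), KHSO5 (as Oxone), K2CO3, Bu4NHSO4 (cat.), MeCN/dimethoxymethane/aq. Na2B4O7 buffer (pH about 10.5), 0 °C
Reagents that add atoms: potassium peroxymonosulfate, [K+].[O-]S(=O)(=O)OO
Why: Shi epoxidation, in which the chiral dioxirane generated from the ketone and KHSO5 transfers oxygen through a spiro transition state to the electron-rich E-trisubstituted C3–C4 alkene, is expected to give the (3R,4R) epoxide with the D-fructose-derived ketone, while the conjugated lactone methylene and the acetoxy-flanked 1,1-disubstituted C8 methylene are much poorer substrates.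

Compound list
1 | geranyl acetate | CC(C)=CCC/C(C)=C/COC(C)=O | starting material
2 | (E)-6,7-epoxy-3,7-dimethyloct-2-en-1-yl acetate (racemic epoxide) | CC1(C)OC1CC/C(C)=C/COC(C)=O | intermediate
3 | (E)-6,7-epoxy-3,7-dimethyloct-2-en-1-ol | CC1(C)OC1CC/C(C)=C/CO | intermediate
4 | (E)-6,7-epoxy-3,7-dimethyloct-2-en-1-yl methanesulfonate (not isolated) | CC1(C)OC1CC/C(C)=C/COS(C)(=O)=O | intermediate
5 | (E)-1-bromo-6,7-epoxy-3,7-dimethyloct-2-ene | CC1(C)OC1CC/C(C)=C/CBr | intermediate
6 | mono-tert-butyl succinate | CC(C)(C)OC(=O)CCC(=O)O | starting material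
7 | (S)-4-benzyl-1,3-oxazolidin-2-one | O=C1OC[C@H](Cc2ccccc2)N1 | starting material
8 | mixed anhydride of 6 with pivalic acid (not isolated) | CC(C)(C)OC(=O)CCC(=O)OC(=O)C(C)(C)C | intermediate
9 | tert-butyl 4-[(4S)-4-benzyl-2-oxo-1,3-oxazolidin-3-yl]-4-oxobutanoate | CC(C)(C)OC(=O)CCC(=O)N1[C@@H](Cc2ccccc2)COC1=O | intermediate
10 | sodium Z-enolate of 9 (not isolated) | CC(C)(C)OC(=O)C/C=C(\[O-])N1[C@@H](Cc2ccccc2)COC1=O.[Na+] | intermediate
11 | tert-butyl (3S,5E)-3-{[(4S)-4-benzyl-2-oxo-1,3-oxazolidin-3-yl]carbonyl}-9,10-epoxy-6,10-dimethylundec-5-enoate (epoxide epimers) | CC(C)(C)OC(=O)C[C@H](C/C=C(C)/CCC1OC1(C)C)C(=O)N1[C@@H](Cc2ccccc2)COC1=O | intermediate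
12 | 9,10-diol corresponding to 11 (not isolated) | CC(C)(C)OC(=O)C[C@H](C/C=C(C)/CCC(O)C(C)(C)O)C(=O)N1[C@@H](Cc2ccccc2)COC1=O | intermediate
13 | tert-butyl (3S,5E)-3-{[(4S)-4-benzyl-2-oxo-1,3-oxazolidin-3-yl]carbonyl}-6-methyl-9-oxonon-5-enoate | CC(C)(C)OC(=O)C[C@H](C/C=C(C)/CCC=O)C(=O)N1[C@@H](Cc2ccccc2)COC1=O | intermediate
14 | hept-6-ynoic acid | C#CCCCCC(=O)O | starting material
15 | 6-iodohept-6-enoic acid | C=C(I)CCCCC(=O)O | intermediate
16 | mixed anhydride of 15 with pivalic acid (not isolated) | C=C(I)CCCCC(=O)OC(=O)C(C)(C)C | intermediate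
17 | (4S)-4-benzyl-3-(6-iodohept-6-enoyl)-1,3-oxazolidin-2-one | C=C(I)CCCCC(=O)N1[C@@H](Cc2ccccc2)COC1=O | intermediate
18 | sodium Z-enolate of 17 (not isolated) | C=C(I)CCC/C=C(\[O-])N1[C@@H](Cc2ccccc2)COC1=O.[Na+] | intermediate
19 | (4S)-4-benzyl-3-[(2S)-6-iodo-2-methylhept-6-enoyl]-1,3-oxazolidin-2-one | C=C(I)CCC[C@H](C)C(=O)N1[C@@H](Cc2ccccc2)COC1=O | intermediate
20 | alkenylchromium dichloride from 19 (not isolated) | C=C([Cr](Cl)Cl)CCC[C@H](C)C(=O)N1[C@@H](Cc2ccccc2)COC1=O | intermediate
21 | coupled bis-imide allylic alcohol, both C7 epimers | O=C(N1[C@@H](Cc2ccccc2)COC1=O)[C@@H](C)CCCC(=C)C(O)CC/C(C)=C/C[C@@H](CC(=O)OC(C)(C)C)C(=O)N1[C@@H](Cc2ccccc2)COC1=O | intermediate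
22 | bis-imide C7 ketone (α-methylene ketone) | O=C(N1[C@@H](Cc2ccccc2)COC1=O)[C@@H](C)CCCC(=C)C(=O)CC/C(C)=C/C[C@@H](CC(=O)OC(C)(C)C)C(=O)N1[C@@H](Cc2ccccc2)COC1=O | intermediate
23 | bis-imide (7S)-allylic alcohol | O=C(N1[C@@H](Cc2ccccc2)COC1=O)[C@@H](C)CCCC(=C)[C@@H](O)CC/C(C)=C/C[C@@H](CC(=O)OC(C)(C)C)C(=O)N1[C@@H](Cc2ccccc2)COC1=O | intermediate
24 | bis-imide (7S)-tert-butyldiphenylsilyl ether | O=C(N1[C@@H](Cc2ccccc2)COC1=O)[C@@H](C)CCCC(=C)[C@@H](O[Si](c3ccccc3)(c3ccccc3)C(C)(C)C)CC/C(C)=C/C[C@@H](CC(=O)OC(C)(C)C)C(=O)N1[C@@H](Cc2ccccc2)COC1=O | intermediate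
25 | tert-butyl (3S,5E,9S,14S)-9-(tert-butyldiphenylsilyloxy)-15-hydroxy-3-(hydroxymethyl)-6,14-dimethyl-10-methylidenepentadec-5-enoate | OC[C@@H](C)CCCC(=C)[C@@H](O[Si](c1ccccc1)(c1ccccc1)C(C)(C)C)CC/C(C)=C/C[C@@H](CC(=O)OC(C)(C)C)CO | intermediate
26 | tert-butyl (3S,5E,9S,14S)-9-(tert-butyldiphenylsilyloxy)-3-formyl-6,14-dimethyl-10-methylidene-15-oxopentadec-5-enoate (seco C13,C14-dialdehyde) | O=C[C@@H](C)CCCC(=C)[C@@H](O[Si](c1ccccc1)(c1ccccc1)C(C)(C)C)CC/C(C)=C/C[C@@H](CC(=O)OC(C)(C)C)C=O | intermediate
27 | tert-butyl 2-[(1S,3E,7S,12S,13R,14R)-7-(tert-butyldiphenylsilyloxy)-13,14-dihydroxy-4,12-dimethyl-8-methylidenecyclotetradec-3-en-1-yl]acetate | C=C1CCC[C@H](C)[C@@H](O)[C@H](O)[C@H](CC(=O)OC(C)(C)C)C/C=C(C)/CC[C@@H]1O[Si](c2ccccc2)(c2ccccc2)C(C)(C)C | intermediate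
28 | 2-[(1S,3E,7S,12S,13R,14R)-7-(tert-butyldiphenylsilyloxy)-13,14-dihydroxy-4,12-dimethyl-8-methylidenecyclotetradec-3-en-1-yl]acetic acid (not isolated) | C=C1CCC[C@H](C)[C@@H](O)[C@H](O)[C@H](CC(=O)O)C/C=C(C)/CC[C@@H]1O[Si](c2ccccc2)(c2ccccc2)C(C)(C)C | intermediate
29 | cis-fused γ-lactone of 28 through the C14 oxygen, 13R-hydroxyl free | C=C1CCC[C@H](C)[C@@H](O)[C@@H]2OC(=O)C[C@@H]2C/C=C(C)/CC[C@@H]1O[Si](c3ccccc3)(c3ccccc3)C(C)(C)C | intermediate
30 | 13-O-triethylsilyl ether of 29 | C=C1CCC[C@H](C)[C@@H](O[Si](CC)(CC)CC)[C@@H]2OC(=O)C[C@@H]2C/C=C(C)/CC[C@@H]1O[Si](c3ccccc3)(c3ccccc3)C(C)(C)C | intermediate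
31 | lithium enolate of 30 (not isolated) | C=C1CCC[C@H](C)[C@@H](O[Si](CC)(CC)CC)[C@@H]2OC([O-])=C[C@@H]2C/C=C(C)/CC[C@@H]1O[Si](c3ccccc3)(c3ccccc3)C(C)(C)C.[Li+] | intermediate
32 | C15-(dimethylaminomethyl) lactone, C15 epimers | C=C1CCC[C@H](C)[C@@H](O[Si](CC)(CC)CC)[C@@H]2OC(=O)C(CN(C)C)[C@@H]2C/C=C(C)/CC[C@@H]1O[Si](c3ccccc3)(c3ccccc3)C(C)(C)C | intermediate
33 | trimethylammonium iodide of 32 (not isolated) | C=C1CCC[C@H](C)[C@@H](O[Si](CC)(CC)CC)[C@@H]2OC(=O)C(C[N+](C)(C)C)[C@@H]2C/C=C(C)/CC[C@@H]1O[Si](c3ccccc3)(c3ccccc3)C(C)(C)C.[I-] | intermediate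
34 | (1S,3E,7S,12S,13R,14R)-7-(tert-butyldiphenylsilyloxy)-13-(triethylsilyloxy)cembra-3,8(19),15(17)-trien-16,14-olide | C=C1CCC[C@H](C)[C@@H](O[Si](CC)(CC)CC)[C@@H]2OC(=O)C(=C)[C@@H]2C/C=C(C)/CC[C@@H]1O[Si](c3ccccc3)(c3ccccc3)C(C)(C)C | intermediate
35 | (1S,3E,7S,12S,13R,14R)-7,13-dihydroxycembra-3,8(19),15(17)-trien-16,14-olide | C=C1CCC[C@H](C)[C@@H](O)[C@@H]2OC(=O)C(=C)[C@@H]2C/C=C(C)/CC[C@@H]1O | intermediate
36 | (1S,3E,7S,12S,13R,14R)-7,13-diacetoxycembra-3,8(19),15(17)-trien-16,14-olide | C=C1CCC[C@H](C)[C@@H](OC(C)=O)[C@@H]2OC(=O)C(=C)[C@@H]2C/C=C(C)/CC[C@@H]1OC(C)=O | intermediate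
37 | (1S,3R,4R,7S,12S,13R,14R)-7,13-diacetoxy-3,4-epoxycembra-8(19),15(17)-dien-16,14-olide (CNP0323853.2) | C=C1CCC[C@H](C)[C@@H](OC(C)=O)[C@@H]2OC(=O)C(=C)[C@@H]2C[C@H]2O[C@]2(C)CC[C@@H]1OC(C)=O | target

Total step count: 23. Longest linear sequence: 19 steps (steps 1–3, 5, 6, 10–23, from geranyl acetate).

Steps most likely to fail

Step 16. The two ketyls may pair with the wrong facial sense, so that stereocontrol at C13 is poor, or they may couple between molecules and give oligomers. The fallback sets out from dialdehyde 26 and assumes that the ring still closes but that the erythro diol epimeric at C13 dominates, tert-butyl 2-[(1S,3E,7S,12S,13S,14R)-7-(tert-butyldiphenylsilyloxy)-13,14-dihydroxy-4,12-dimethyl-8-methylidenecyclotetradec-3-en-1-yl]acetate F1. C13 is then set by ketone reduction instead of by the coupling. Trifluoroacetic acid in CH2Cl2 at 0 °C should take F1 through the 13-epi dihydroxy acid F2 to the 13-epi hydroxy lactone F3. Dess–Martin periodinane should oxidise F3 to the C13 ketone F4, whose flanking centres C12 and C14 are not exposed to base. LiBH(s-Bu)3 in THF at −78 °C, a bulky non-chelating hydride, should then attack anti to the C14 acyloxy substituent (polar Felkin–Anh control, the stronger of the two adjacent directing groups) and give the threo 13R alcohol. This is hydroxy lactone 29, where the route is rejoined.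

Step 23. The conformational face preference of the macrocycle may override the catalyst, so that oxygen arrives on the wrong face of the C3–C4 alkene, or oxidation may stray to the C8 methylene. The fallback sets out from diacetate 36 and delivers the oxygen in two steps from the opposite face. N-Bromosuccinimide in THF/H2O at 0 °C should form the bromonium ion on the face that direct oxygen transfer prefers, and water should open it anti at the tertiary C4. The product is the (3S)-bromo-(4R)-hydroxy bromohydrin F5. Cs2CO3 in MeCN at rt should then close the epoxide by intramolecular SN2 displacement with inversion at C3, without methanolysis of the acetates or addition to the lactone methylene. This gives target 37 directly.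

Step 17. Protonation of the trisubstituted alkene with transannular cyclisation, or partial loss of the silyl ether, may compete with cleavage of the tert-butyl ester. The fallback sets out from diol 27 and avoids protic acid. Me3SiOTf with 2,6-lutidine in CH2Cl2 at 0 °C should convert the tert-butyl ester into the trimethylsilyl ester (silyl transfer with loss of isobutene) and silylate both hydroxyls, giving the tris(trimethylsilyl) derivative F6. Brief treatment with K2CO3 in MeOH followed by acidification to pH 4 with citric acid should free dihydroxy acid 28. This is closed with 1-ethyl-3-(3-dimethylaminopropyl)carbodiimide hydrochloride and 4-(dimethylamino)pyridine in CH2Cl2 to hydroxy lactone 29, where the route is rejoined.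

Further compounds
F1 | step 16 | tert-butyl 2-[(1S,3E,7S,12S,13S,14R)-7-(tert-butyldiphenylsilyloxy)-13,14-dihydroxy-4,12-dimethyl-8-methylidenecyclotetradec-3-en-1-yl]acetate (13-epi diol) | C=C1CCC[C@H](C)[C@H](O)[C@H](O)[C@H](CC(=O)OC(C)(C)C)C/C=C(C)/CC[C@@H]1O[Si](c2ccccc2)(c2ccccc2)C(C)(C)C
F2 | step 16 | 13-epi dihydroxy acid (13S epimer of 28) | C=C1CCC[C@H](C)[C@H](O)[C@H](O)[C@H](CC(=O)O)C/C=C(C)/CC[C@@H]1O[Si](c2ccccc2)(c2ccccc2)C(C)(C)C
F3 | step 16 | 13-epi hydroxy lactone (13S epimer of 29) | C=C1CCC[C@H](C)[C@H](O)[C@@H]2OC(=O)C[C@@H]2C/C=C(C)/CC[C@@H]1O[Si](c3ccccc3)(c3ccccc3)C(C)(C)C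
F4 | step 16 | C13 ketone of the lactone (13-oxo analogue of 29) | C=C1CCC[C@H](C)C(=O)[C@@H]2OC(=O)C[C@@H]2C/C=C(C)/CC[C@@H]1O[Si](c3ccccc3)(c3ccccc3)C(C)(C)C
F5 | step 23 | (1S,3S,4R,7S,12S,13R,14R)-7,13-diacetoxy-3-bromo-4-hydroxycembra-8(19),15(17)-dien-16,14-olide (bromohydrin) | C=C1CCC[C@H](C)[C@@H](OC(C)=O)[C@@H]2OC(=O)C(=C)[C@@H]2C[C@H](Br)[C@](C)(O)CC[C@@H]1OC(C)=O
F6 | step 17 | trimethylsilyl ester and 13,14-bis(trimethylsilyl) ether of acid 28 | C=C1CCC[C@H](C)[C@@H](O[Si](C)(C)C)[C@H](O[Si](C)(C)C)[C@H](CC(=O)O[Si](C)(C)C)C/C=C(C)/CC[C@@H]1O[Si](c2ccccc2)(c2ccccc2)C(C)(C)C
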